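**Retrosynthetic overview**

1. The strategy rests on ring B of the naphthazarin (C4a, C5, C6, C7, C8, C8a): oxygen on C5 and C8, hydrogen on C6 and C7. This is the pattern of the conjugated bis(silyl enol ether) of cyclohexane-1,4-dione once its CH2–CH2 unit is removed.
2. Last disconnection: the C1'–O acyl bond, giving (S)-alkannin and 3-acetoxy-3-methylbutanoic acid. The tertiary β-acetoxy ester and a benzylic acyloxy group on a hydroquinone-level ring would not tolerate amine base, about 190 °C or the leuco stage, so C1'–O crosses the key step as its Me3Si ether.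
3. Key disconnection: C4a–C5 and C8–C8a of ring B. This is a [4+2] addition of 1,4-bis(trimethylsilyloxy)cyclohexa-1,3-diene to the unsubstituted C=C of the (S)-side-chain 1,4-benzoquinone, then enol silylation of ring A and Alder–Rickert loss of ethylene. Oxidative desilylation then gives the naphthazarin.
4. The quinone comes from 1,4-dimethoxybenzene: C2–C1' by aryllithium addition to the Weinreb amide of 4-methylpent-3-enoic acid, C1' (S) by CBS reduction, ring A unmasked by oxidative demethylation.
5. Ring order: ring A is bought as the arene and carried as the quinone; ring B is closed second, in the key step.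

Key step: step 7

Remark: naphthalene numbering is used for the bicyclic core and C1' is the side-chain carbinol carbon; the descriptor stays (S) in every intermediate because the priority order O > ring carbon > CH2 > H never changes.

**Route**

Step 1
Reactants: 1 4-methylpent-3-enoic acid
Product: 2 N-methoxy-N,4-dimethylpent-3-enamide
Conditions: 1,1'-carbonyldiimidazole (1.1 equiv), CH2Cl2, rt; then MeNH(OMe)·HCl (1.2 equiv), rt
Reagents that add atoms: N,O-dimethylhydroxylamine hydrochloride, CNOC.Cl
Why: Weinreb amide formation through the acyl imidazolide should proceed under near-neutral conditions that leave the β,γ-alkene out of conjugation.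

Step 2
Reactants: 3 1,4-dimethoxybenzene; 2 N-methoxy-N,4-dimethylpent-3-enamide
Product: 5 1-(2,5-dimethoxyphenyl)-4-methylpent-3-en-1-one, via 2,5-dimethoxyphenyllithium 4 (not isolated)
Conditions: 3 (1.2 equiv), n-BuLi (1.15 equiv), TMEDA, THF, 0 °C, 1 h; then 2, –78 °C → –20 °C; sat. aq. NH4Cl
Reagents that add atoms: none
Why: Directed ortho-lithiation followed by Weinreb ketone synthesis should stop at the ketone because the chelated tetrahedral lithium adduct collapses only on work-up, and at –78 °C addition of the aryllithium should outrun deprotonation of the amide α-CH2.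

Step 3
Reactants: 5 1-(2,5-dimethoxyphenyl)-4-methylpent-3-en-1-one
Product: 6 (S)-1-(2,5-dimethoxyphenyl)-4-methylpent-3-en-1-ol
Conditions: (R)-2-methyl-CBS-oxazaborolidine (0.2 equiv), catecholborane (1.5 equiv), toluene, –78 °C; MeOH, then 1 M NaOH wash
Reagents that add atoms: none
Why: In this Corey–Bakshi–Shibata reduction the (R)-oxazaborolidine treats the aryl group as the large substituent and delivers hydride to the face that gives the (S)-carbinol (the (S)-catalyst gives (R)-1-phenylethanol from acetophenone, and the priority order is the same here), while catecholborane at –78 °C should not hydroborate the trisubstituted alkene.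

Step 4
Reactants: 6 (S)-1-(2,5-dimethoxyphenyl)-4-methylpent-3-en-1-ol
Product: 7 (S)-2-(1-hydroxy-4-methylpent-3-en-1-yl)cyclohexa-2,5-diene-1,4-dione
Conditions: (NH4)2Ce(NO3)6 (2.2 equiv), MeCN–H2O, 0 °C, 15 min
Reagents that add atoms: water, O
Why: Oxidative demethylation of a 1,4-dimethoxyarene by tetravalent cerium should give the p-quinone within minutes at 0 °C, faster than oxidation of the carbinol or the alkene, and the C1' centre is not touched.

Step 5
Reactants: 7 (S)-2-(1-hydroxy-4-methylpent-3-en-1-yl)cyclohexa-2,5-diene-1,4-dione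
Product: 8 (S)-2-[4-methyl-1-(trimethylsilyloxy)pent-3-en-1-yl]cyclohexa-2,5-diene-1,4-dione
Conditions: N,O-bis(trimethylsilyl)acetamide (1.5 equiv), CH2Cl2, rt; evaporate under high vacuum, use crude
Reagents that add atoms: N,O-bis(trimethylsilyl)acetamide, CC(=N[Si](C)(C)C)O[Si](C)(C)C
Why: Neutral O-silylation by a silyl amide should mask the hydroxyl, so that it neither protonates the silyl enol ether diene nor lets the hydroxyalkyl quinone tautomerise, without any nucleophilic base that could add to the quinone.

Step 6
Reactants: 9 cyclohexane-1,4-dione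
Product: 10 1,4-bis(trimethylsilyloxy)cyclohexa-1,3-diene
Conditions: Me3SiCl (2.5 equiv), NaI (2.5 equiv), Et3N (3 equiv), MeCN, rt; pentane extraction, distil under Ar
Reagents that add atoms: chlorotrimethylsilane, C[Si](C)(C)Cl
Why: Double silyl enol ether formation with Me3SiI made in the flask runs under equilibrating conditions, which should favour the conjugated 1,3-diene over the skipped 1,4-isomer.

Step 7
Reactants: 8 (S)-2-[4-methyl-1-(trimethylsilyloxy)pent-3-en-1-yl]cyclohexa-2,5-diene-1,4-dione; 10 1,4-bis(trimethylsilyloxy)cyclohexa-1,3-diene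
Product: 13 (S)-trimethyl({4-methyl-1-[1,4,5,8-tetrakis(trimethylsilyloxy)naphthalen-2-yl]pent-3-en-1-yl}oxy)silane, via ethano-bridged ene-dione adduct 11 (not isolated), via ring A bis(silyl ether) 12 (not isolated)
Conditions: 10 (1.3 equiv), toluene, rt; then Me3SiCl (3 equiv), Et3N (4 equiv), 0 °C → rt; filter under Ar, evaporate; degassed o-dichlorobenzene, 190 °C, sealed tube
Reagents that add atoms: chlorotrimethylsilane, C[Si](C)(C)Cl
Why: A thermal suprafacial [4+2] cycloaddition (quinone Diels–Alder reaction) of the electron-rich diene 10 across the electron-poor C5=C6 bond of quinone 8 forms C4a–C5 and C8–C8a and closes ring B by intermolecular annulation as the bicyclo[2.2.2]octene 11. Me3SiCl/Et3N then removes the acidic C4a–H and C8a–H and traps both enolates to give the aromatic ring A bis(silyl ether) 12, in which the bridgehead OSiMe3 groups cannot be lost by β-elimination because that would need a bridgehead alkene. On heating, the cyclohexene made up of C6=C7, C5, C8 and the CH2–CH2 bridge undergoes retro-[4+2] (Alder–Rickert reaction), ethylene escapes and ring B becomes the second ring of a naphthalene. The closest known reactions are the additions of 1-alkoxy- and 1-silyloxycyclohexa-1,3-dienes to quinones and alkynes followed by ethylene extrusion. No lasting stereocentre is made: the sp3 centres C4a, C5, C8 and C8a of 11 and 12 are erased on aromatisation and C1' is a spectator. The step needs site selectivity for the unsubstituted over the C2-substituted quinone C=C, which its lower substitution and higher electrophilicity should secure, the symmetric diene leaves no regiochemical choice, and because extrusion from the benzo-fused bicycle gains only the resonance energy of the second naphthalene ring and is expected to need about 190 °C, C1'–O is carried as a silyl ether and not as the heat- and base-labile acyloxy group.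

Step 8
Reactants: 13 (S)-trimethyl({4-methyl-1-[1,4,5,8-tetrakis(trimethylsilyloxy)naphthalen-2-yl]pent-3-en-1-yl}oxy)silane
Product: 14 (S)-alkannin, (S)-5,8-dihydroxy-2-(1-hydroxy-4-methylpent-3-en-1-yl)naphthalene-1,4-dione
Conditions: (NH4)2Ce(NO3)6 (2.1 equiv), MeCN–H2O, 0 °C, 10 min; aqueous work-up
Reagents that add atoms: none
Why: In this oxidative desilylation tetravalent cerium should take two electrons from the electron-rich tetrasilyloxynaphthalene while the silyl ethers hydrolyse in the acidic aqueous medium, so that the leuco stage never accumulates, the hydrogen-bonded naphthazarin resists further oxidation and the C1'–O bond is not broken.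

Step 9
Reactants: 15 3-hydroxy-3-methylbutanoic acid
Product: 16 3-acetoxy-3-methylbutanoic acid
Conditions: AcCl (excess, neat), 0 °C → rt; evaporate; H2O–THF
Reagents that add atoms: acetyl chloride, CC(=O)Cl
Why: O-Acetylation of a tertiary hydroxy acid with neat acetyl chloride needs no base (as for 2-hydroxyisobutyric acid), and any mixed anhydride at the carboxyl group should be hydrolysed again on aqueous work-up.

Step 10
Reactants: 14 (S)-alkannin; 16 3-acetoxy-3-methylbutanoic acid
Product: 17 (S)-1-(5,8-dihydroxy-1,4-dioxo-1,4-dihydronaphthalen-2-yl)-4-methylpent-3-en-1-yl 3-acetoxy-3-methylbutanoate (target)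
Conditions: DCC (1.2 equiv), DMAP (0.1 equiv), CH2Cl2, 0 °C → rt
Reagents that add atoms: none
Why: In this Steglich esterification the side-chain secondary hydroxyl should be the only reactive oxygen because both phenols are held in hydrogen bonds to the quinone carbonyls, and acyl transfer to oxygen leaves the C1'–O bond and so the (S) configuration untouched.

**Compound list**

1 | 4-methylpent-3-enoic acid | CC(C)=CCC(=O)O | starting material
2 | N-methoxy-N,4-dimethylpent-3-enamide | CON(C)C(=O)CC=C(C)C | intermediate
3 | 1,4-dimethoxybenzene | COc1ccc(OC)cc1 | starting material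
4 | 2,5-dimethoxyphenyllithium | COc1ccc(OC)c([Li])c1 | intermediate
5 | 1-(2,5-dimethoxyphenyl)-4-methylpent-3-en-1-one | COc1ccc(OC)c(C(=O)CC=C(C)C)c1 | intermediate
6 | (S)-1-(2,5-dimethoxyphenyl)-4-methylpent-3-en-1-ol | O[C@@H](CC=C(C)C)c1cc(OC)ccc1OC | intermediate
7 | (S)-2-(1-hydroxy-4-methylpent-3-en-1-yl)cyclohexa-2,5-diene-1,4-dione | O[C@@H](CC=C(C)C)C1=CC(=O)C=CC1=O | intermediate
8 | (S)-2-[4-methyl-1-(trimethylsilyloxy)pent-3-en-1-yl]cyclohexa-2,5-diene-1,4-dione | C[Si](C)(C)O[C@@H](CC=C(C)C)C1=CC(=O)C=CC1=O | intermediate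
9 | cyclohexane-1,4-dione | O=C1CCC(=O)CC1 | starting material
10 | 1,4-bis(trimethylsilyloxy)cyclohexa-1,3-diene | C[Si](C)(C)OC1=CC=C(O[Si](C)(C)C)CC1 | intermediate
11 | 2-[(S)-4-methyl-1-(trimethylsilyloxy)pent-3-en-1-yl]-5,8-bis(trimethylsilyloxy)-4a,5,8,8a-tetrahydro-5,8-ethanonaphthalene-1,4-dione (cis ring fusion, both diastereomers at the transient ring centres) | C[Si](C)(C)O[C@@H](CC=C(C)C)C1=CC(=O)C2C(C1=O)C1(O[Si](C)(C)C)CCC2(O[Si](C)(C)C)C=C1 | intermediate
12 | 2-[(S)-4-methyl-1-(trimethylsilyloxy)pent-3-en-1-yl]-1,4,5,8-tetrakis(trimethylsilyloxy)-5,8-dihydro-5,8-ethanonaphthalene (both bridgehead diastereomers) | C[Si](C)(C)O[C@@H](CC=C(C)C)c1cc(O[Si](C)(C)C)c2c(c1O[Si](C)(C)C)C1(O[Si](C)(C)C)CCC2(O[Si](C)(C)C)C=C1 | intermediate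
13 | (S)-trimethyl({4-methyl-1-[1,4,5,8-tetrakis(trimethylsilyloxy)naphthalen-2-yl]pent-3-en-1-yl}oxy)silane | C[Si](C)(C)O[C@@H](CC=C(C)C)c1cc(O[Si](C)(C)C)c2c(O[Si](C)(C)C)ccc(O[Si](C)(C)C)c2c1O[Si](C)(C)C | intermediate
14 | (S)-alkannin, (S)-5,8-dihydroxy-2-(1-hydroxy-4-methylpent-3-en-1-yl)naphthalene-1,4-dione | O[C@@H](CC=C(C)C)C1=CC(=O)c2c(O)ccc(O)c2C1=O | intermediate
15 | 3-hydroxy-3-methylbutanoic acid | CC(C)(O)CC(=O)O | starting material
16 | 3-acetoxy-3-methylbutanoic acid | CC(=O)OC(C)(C)CC(=O)O | intermediate
17 | (S)-1-(5,8-dihydroxy-1,4-dioxo-1,4-dihydronaphthalen-2-yl)-4-methylpent-3-en-1-yl 3-acetoxy-3-methylbutanoate | CC(=O)OC(C)(C)CC(=O)O[C@@H](CC=C(C)C)C1=CC(=O)c2c(O)ccc(O)c2C1=O | target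

**Step count**

Total step count: 10. Longest linear sequence: 8 steps (steps 1, 2, 3, 4, 5, 7, 8, 10).

**Steps most likely to fail**

1. Step 7. Electron transfer from the very electron-rich diene to the quinone may aromatise the diene and reduce the quinone in place of cycloaddition. Ethylene loss from the benzo-fused bicycle may also need a temperature at which hexamethyldisiloxane is eliminated across C1–O and C1'–O.
Fallback: it sets out from 12 (made as in step 7 up to the filtration) and comes back at 14. The ring A bis(silyl ether) is oxidised with 2,3-dichloro-5,6-dicyano-1,4-benzoquinone (CH2Cl2, 0 °C) to the ethano-bridged quinone (S)-2-[4-methyl-1-(trimethylsilyloxy)pent-3-en-1-yl]-5,8-bis(trimethylsilyloxy)-5,8-dihydro-5,8-ethanonaphthalene-1,4-dione F1. In F1 C4a=C8a is an isolated alkene between two carbonyls, so this true bicyclo[2.2.2]octa-2,5-diene should lose ethylene in refluxing toluene (about 110 °C, the classical quinone variant of the Alder–Rickert reaction). This gives (S)-2-[4-methyl-1-(trimethylsilyloxy)pent-3-en-1-yl]-5,8-bis(trimethylsilyloxy)naphthalene-1,4-dione F2. Dilute HCl in THF then removes the three silyl groups and returns to the route at alkannin 14, so that step 8 is not needed.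

2. Step 8. While the ring system is still a tetraoxygenated, very electron-rich naphthalene, the C1'–O bond may ionise (loss of the benzylic oxygen or ring closure of the hydroxyl onto the alkene), and the cerium oxidant may over-oxidise ring B or the carbinol.
Fallback: it sets out from quinone 8 and comes back at 14. 2,5-Bis(trimethylsilyloxy)furan F3 (from succinic anhydride, Me3SiCl, Et3N, cat. ZnCl2, MeCN) adds to the same C5=C6 bond of 8 (CH2Cl2, –20 °C → rt). The product is the oxygen-bridged adduct 2-[(S)-4-methyl-1-(trimethylsilyloxy)pent-3-en-1-yl]-5,8-bis(trimethylsilyloxy)-4a,5,8,8a-tetrahydro-5,8-epoxynaphthalene-1,4-dione F4. Dilute HCl in THF opens the two bridgehead silyl ketals, C5 and C8 become carbonyls and double enolisation of the tetraketone gives the naphthazarin 14 directly. No oxidant is used and no tetraoxygenated naphthalene lies on the way.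

3. Step 2. The aryllithium may deprotonate the doubly activated α-CH2 of the β,γ-unsaturated amide instead of adding, which returns the arene and lets the alkene migrate into conjugation.
Fallback: it sets out from 4 (made as in step 2) and comes back at 6, bypassing steps 1 and 3 as well. The aryllithium is quenched with DMF (–78 °C → 0 °C) to give 2,5-dimethoxybenzaldehyde F5. Brown allylation with (–)-B-allyldiisopinocampheylborane (the reagent that turns benzaldehyde into (S)-1-phenylbut-3-en-1-ol; Et2O, –78 °C; then NaOH, H2O2) should give (S)-1-(2,5-dimethoxyphenyl)but-3-en-1-ol F6. Cross-metathesis with 2-methylbut-2-ene (second-generation Grubbs catalyst, RuCl2(=CHPh)(PCy3)(H2IMes), CH2Cl2, 40 °C) installs the trisubstituted alkene and gives (S)-alcohol 6.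

**Further compounds**

F1 | step 7 | (S)-2-[4-methyl-1-(trimethylsilyloxy)pent-3-en-1-yl]-5,8-bis(trimethylsilyloxy)-5,8-dihydro-5,8-ethanonaphthalene-1,4-dione | C[Si](C)(C)O[C@@H](CC=C(C)C)C1=CC(=O)C2=C(C1=O)C1(O[Si](C)(C)C)CCC2(O[Si](C)(C)C)C=C1
F2 | step 7 | (S)-2-[4-methyl-1-(trimethylsilyloxy)pent-3-en-1-yl]-5,8-bis(trimethylsilyloxy)naphthalene-1,4-dione | C[Si](C)(C)O[C@@H](CC=C(C)C)C1=CC(=O)c2c(O[Si](C)(C)C)ccc(O[Si](C)(C)C)c2C1=O
F3 | step 8 | 2,5-bis(trimethylsilyloxy)furan | C[Si](C)(C)Oc1ccc(O[Si](C)(C)C)o1
F4 | step 8 | 2-[(S)-4-methyl-1-(trimethylsilyloxy)pent-3-en-1-yl]-5,8-bis(trimethylsilyloxy)-4a,5,8,8a-tetrahydro-5,8-epoxynaphthalene-1,4-dione | C[Si](C)(C)O[C@@H](CC=C(C)C)C1=CC(=O)C2C(C1=O)C1(O[Si](C)(C)C)OC2(O[Si](C)(C)C)C=C1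
F5 | step 2 | 2,5-dimethoxybenzaldehyde | COc1ccc(OC)c(C=O)c1
F6 | step 2 | (S)-1-(2,5-dimethoxyphenyl)but-3-en-1-ol | O[C@@H](CC=C)c1cc(OC)ccc1OC
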